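**Retrosynthetic overview**

- Cembrane numbering: C1 ring-fusion CH, C2 lactone O–CH, C3=C4(Me), C5, C6(OAc), C7=C8(Me), C9, C10(OAc), C11=C12(Me), C13, C14; lactone C15(=C17H2)–C16(=O)–O–C2.
- Enabling feature: C2(O-lactone)–C3=C4(Me)–C5–C6(O) is the 1,4-adduct of a C2=C3–C4(Me)=C5 diene, with an aldehyde carbon (C6) added at C5 and the C16 carboxyl oxygen added at C2. The 14-membered ring and the five-membered ring O–C2–C1–C15–C16 can therefore both come from one acyclic diene/enal/tert-butyl ester.
- Key disconnection: C5–C6 (closes the carbocycle) together with C2–O (closes the lactone) in a silylium-triggered Prins macrocyclization/lactonization; the carbocycle forms first, the lactone second, in the same flask.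
- Acyclic precursor: C10–C14 and C1 from geranyl acetate; C15–C17 from tert-butyl acrylate (Morita–Baylis–Hillman); C2–C5 from 2-methylbut-1-en-3-yne (copper-catalysed SN2′ dienylation sets C1); C6–C9 from 3-methylbut-2-enal (vinylogous Mukaiyama aldol sets C10).
- Endgame: both C6 epimers are funnelled to 6S by oxidation and Corey–Bakshi–Shibata reduction, then acetylated.

Key step: step 11

**Route**

Step 1
Reactants: 1 geranyl acetate
Product: 2 (2E)-5-(3,3-dimethyloxiran-2-yl)-3-methylpent-2-en-1-yl acetate (racemic at the epoxide)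
Conditions: mCPBA (1.05 equiv), NaHCO3, CH2Cl2, −20 to 0 °C
Reagents that add atoms: mCPBA, O=C(OO)c1cccc(Cl)c1
Why: Prilezhaev epoxidation should take the remote trisubstituted alkene, which is more electron-rich than the one deactivated by the allylic acetate; the epoxide stereocentre is lost in step 2.

Step 2
Reactants: 2 (2E)-5-(3,3-dimethyloxiran-2-yl)-3-methylpent-2-en-1-yl acetate
Product: 3 (2E)-3-methyl-6-oxohex-2-en-1-yl acetate
Conditions: H5IO6 (1.1 equiv), THF/H2O, 0 °C
Reagents that add atoms: none
Why: Periodic acid opens the epoxide and cleaves the resulting glycol (Malaprade-type cleavage) to the aldehyde that becomes C1, leaving the E alkene and the acetate untouched.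

Step 3
Reactants: 3 (2E)-3-methyl-6-oxohex-2-en-1-yl acetate; 4 tert-butyl acrylate
Product: 5 tert-butyl (6E)-8-acetoxy-3-hydroxy-6-methyl-2-methylideneoct-6-enoate (racemic)
Conditions: DABCO (1.0 equiv), 4 (3 equiv), 1,4-dioxane/H2O 1:1, rt
Reagents that add atoms: none
Why: Morita–Baylis–Hillman reaction of the unhindered aliphatic aldehyde installs C15–C17 and the tert-butyl ester that later acts as the internal nucleophile; the racemic carbinol centre is erased in step 4.

Step 4
Reactants: 5 tert-butyl (6E)-8-acetoxy-3-hydroxy-6-methyl-2-methylideneoct-6-enoate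
Product: 6 tert-butyl (2Z,6E)-8-acetoxy-2-(bromomethyl)-6-methylocta-2,6-dienoate
Conditions: NBS, Me2S (premixed), CH2Cl2, 0 °C to rt
Reagents that add atoms: N-bromosuccinimide, O=C1CCC(=O)N1Br
Why: Activation of the allylic alcohol as its alkoxysulfonium salt and SN2′ attack of bromide should give the thermodynamically preferred (Z)-2-(bromomethyl)enoate, the electrophile for step 5.

Step 5
Reactants: 6 tert-butyl (2Z,6E)-8-acetoxy-2-(bromomethyl)-6-methylocta-2,6-dienoate; 7 2-methylbut-1-en-3-yne
Product: 9 tert-butyl (3S,6E)-8-acetoxy-6-methyl-2-methylidene-3-[(1E)-3-methylbuta-1,3-dien-1-yl]oct-6-enoate (C3 is C1 of the target; same spatial arrangement as 1R in the lactones), via dienylalane 8 (not isolated)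
Conditions: 7, i-Bu2AlH, hexanes, 50 °C (sealed); then 6, CuCl2·2H2O (5 mol %), chiral sulfonate-bearing imidazolinium salt (N-heterocyclic carbene precursor, 5.5 mol %), THF, −15 °C
Reagents that add atoms: none
Why: Syn-hydroalumination gives the (E)-dienylalane, and copper-catalysed enantioselective SN2′ allylic substitution (conjugate addition to the enoate, then loss of bromide) should transfer the dienyl group to C1, whose configuration is set by the chiral carbene ligand, the ligand antipode being chosen to give 3S.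

Step 6
Reactants: 9 tert-butyl (3S,6E)-8-acetoxy-6-methyl-2-methylidene-3-[(1E)-3-methylbuta-1,3-dien-1-yl]oct-6-enoate
Product: 10 tert-butyl (3S,6E)-8-hydroxy-6-methyl-2-methylidene-3-[(1E)-3-methylbuta-1,3-dien-1-yl]oct-6-enoate
Conditions: Novozym 435 (immobilized Candida antarctica lipase B), pH 7 phosphate buffer/MTBE, 30 °C
Reagents that add atoms: none
Why: Lipase-catalysed hydrolysis should cleave the unhindered primary acetate at neutral pH, sparing the tert-butyl ester and the base-sensitive doubly allylic C1–H.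

Step 7
Reactants: 10 tert-butyl (3S,6E)-8-hydroxy-6-methyl-2-methylidene-3-[(1E)-3-methylbuta-1,3-dien-1-yl]oct-6-enoate
Product: 11 tert-butyl (3S,6E)-6-methyl-2-methylidene-3-[(1E)-3-methylbuta-1,3-dien-1-yl]-8-oxooct-6-enoate
Conditions: activated MnO2, CH2Cl2, rt
Reagents that add atoms: none
Why: MnO2 oxidation of the allylic alcohol should give the E enal (the C10 aldehyde) under neutral conditions that leave the diene, the acrylate and C1 untouched.

Step 8
Reactants: 12 3-methylbut-2-enal
Product: 13 tert-butyl(dimethyl){[(1E)-3-methylbuta-1,3-dien-1-yl]oxy}silane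
Conditions: TBSOTf, Et3N, Et2O, 0 °C
Reagents that add atoms: tert-butyldimethylsilyl trifluoromethanesulfonate, CC(C)(C)[Si](C)(C)OS(=O)(=O)C(F)(F)F
Why: Soft enolization (O-silylation, then γ-deprotonation by the amine) should give the extended E-configured silyl dienol ether.

Step 9
Reactants: 11 tert-butyl (3S,6E)-6-methyl-2-methylidene-3-[(1E)-3-methylbuta-1,3-dien-1-yl]-8-oxooct-6-enoate; 13 tert-butyl(dimethyl){[(1E)-3-methylbuta-1,3-dien-1-yl]oxy}silane
Product: 14 tert-butyl (3S,6E,8S,10E)-8-hydroxy-6,10-dimethyl-2-methylidene-3-[(1E)-3-methylbuta-1,3-dien-1-yl]-12-oxododeca-6,10-dienoate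
Conditions: 4-(indol-3-ylmethyl)-2-phenyl-3-tosyl-1,3,2-oxazaborolidin-5-one (from N-tosyltryptophan and PhBCl2, 1.2 equiv, antipode chosen to give 8S), i-PrOH (1.2 equiv), EtCN, −78 °C
Reagents that add atoms: none
Why: In this vinylogous Mukaiyama aldol reaction the chiral boron Lewis acid activates the enal and the γ-carbon of 13 adds to one carbonyl face, which sets C10 (8S in 14) under reagent control and gives the E enal (C6 aldehyde) directly.

Step 10
Reactants: 14 tert-butyl (3S,6E,8S,10E)-8-hydroxy-6,10-dimethyl-2-methylidene-3-[(1E)-3-methylbuta-1,3-dien-1-yl]-12-oxododeca-6,10-dienoate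
Product: 15 tert-butyl (3S,6E,8S,10E)-8-acetoxy-6,10-dimethyl-2-methylidene-3-[(1E)-3-methylbuta-1,3-dien-1-yl]-12-oxododeca-6,10-dienoate
Conditions: Ac2O, pyridine, DMAP (cat.), CH2Cl2, 0 °C
Reagents that add atoms: acetic anhydride, CC(=O)OC(C)=O
Why: DMAP-catalysed acetylation of the secondary alcohol installs the C10 acetate without base strong enough to touch C1–H or isomerize the enal.

Step 11
Reactants: 15 tert-butyl (3S,6E,8S,10E)-8-acetoxy-6,10-dimethyl-2-methylidene-3-[(1E)-3-methylbuta-1,3-dien-1-yl]-12-oxododeca-6,10-dienoate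
Product: 17 (1R,2S,3E,7E,10S,11E)-10-acetoxy-6-hydroxycembra-3,7,11,15(17)-tetraen-16,2-olide (both C6 epimers), via trimethylsilyl ether 16 (not isolated)
Conditions: Me3SiNTf2 (1.3 equiv), 2,6-di-tert-butyl-4-methylpyridine (2 equiv), CH2Cl2, −78 °C, 15 added by syringe pump (final 1 mM); pyridine/MeOH quench; then aq. citric acid, THF, 0 °C
Reagents that add atoms: none
Why: Proposed new method: Me3SiNTf2 silylates the enal oxygen, C5 (the CH2 terminus of the s-trans C2=C3–C4(Me)=C5 diene) adds to C6, and the 3E allyl cation C2–C3–C4 so formed inside the new carbocycle is captured at C2 by the carbonyl oxygen of the tert-butyl ester, whose tert-butyl group leaves as isobutene while the hindered pyridine takes the proton. The closest known reaction types are the Lewis-acid-promoted ene/Prins macrocyclization of a remote 1,1-disubstituted alkene onto a conjugated aldehyde, which gives 14-membered carbocycles, and the 1,4-halolactonization of conjugated dienoic acids and their tert-butyl esters, with a silylated aldehyde here taking the place of the halonium ion. The carbocycle closes 14-exo-trig at the carbonyl carbon and the lactone closes 5-exo at the allyl cation terminus C2, because closure at C4 would put an E double bond into a seven-membered ring. C2 is controlled by C1, since the cation is trapped through the rotamer with C1–H in the allyl plane (least allylic 1,3-strain), which places C14 and C3 trans on the lactone, and any cis lactone can re-ionize and re-close to the trans isomer, while C3=C4 is E because the diene reacts s-trans. C6 is formed without control and both epimers are carried on, since steps 12 and 13 rewrite this centre. The step needs C–C bond formation at the diene and not at the other alkenes (C7=C8 is conjugated, and C7=C8 or C11=C12 would have to close a small ring around an E alkene), cation capture by oxygen and not proton loss (a silyl ether cannot serve as the internal base of an ene reaction and the hindered pyridine is a poor one), and cyclization over oligomerization (slow addition, high dilution).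

Step 12
Reactants: 17 (1R,2S,3E,7E,10S,11E)-10-acetoxy-6-hydroxycembra-3,7,11,15(17)-tetraen-16,2-olide (both C6 epimers)
Product: 18 (1R,2S,3E,7E,10S,11E)-10-acetoxy-6-oxocembra-3,7,11,15(17)-tetraen-16,2-olide
Conditions: activated MnO2, CH2Cl2, rt
Reagents that add atoms: none
Why: MnO2 oxidation of the secondary allylic alcohol should convert both C6 epimers into one enone under neutral conditions that spare the lactone, the acetate and the C5 methylene.

Step 13
Reactants: 18 (1R,2S,3E,7E,10S,11E)-10-acetoxy-6-oxocembra-3,7,11,15(17)-tetraen-16,2-olide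
Product: 19 (1R,2S,3E,6S,7E,10S,11E)-10-acetoxy-6-hydroxycembra-3,7,11,15(17)-tetraen-16,2-olide
Conditions: (R)-2-methyl-CBS-oxazaborolidine (0.3 equiv), catecholborane, toluene, −78 °C
Reagents that add atoms: none
Why: In this Corey–Bakshi–Shibata reduction the C7=C8 alkenyl group acts as the large and the C5 methylene as the small substituent, so the (R)-catalyst should deliver hydride to the face that gives 6S, and 1,2-reduction at low temperature should leave the lactone, acetate and alkenes untouched.

Step 14
Reactants: 19 (1R,2S,3E,6S,7E,10S,11E)-10-acetoxy-6-hydroxycembra-3,7,11,15(17)-tetraen-16,2-olide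
Product: 20 (1R,2S,3E,6S,7E,10S,11E)-6,10-diacetoxycembra-3,7,11,15(17)-tetraen-16,2-olide (target, CID11069750)
Conditions: Ac2O, pyridine, DMAP (cat.), CH2Cl2, 0 °C to rt
Reagents that add atoms: acetic anhydride, CC(=O)OC(C)=O
Why: DMAP-catalysed acetylation of the C6 alcohol with retention should complete the target.

**Compound list**

1 | geranyl acetate, (2E)-3,7-dimethylocta-2,6-dien-1-yl acetate | CC(C)=CCC/C(C)=C/COC(C)=O | starting material
2 | (2E)-5-(3,3-dimethyloxiran-2-yl)-3-methylpent-2-en-1-yl acetate (racemic at the epoxide) | CC1(C)OC1CC/C(C)=C/COC(C)=O | intermediate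
3 | (2E)-3-methyl-6-oxohex-2-en-1-yl acetate | O=CCC/C(C)=C/COC(C)=O | intermediate
4 | tert-butyl acrylate | C=CC(=O)OC(C)(C)C | starting material
5 | tert-butyl (6E)-8-acetoxy-3-hydroxy-6-methyl-2-methylideneoct-6-enoate (racemic) | C=C(C(=O)OC(C)(C)C)C(O)CC/C(C)=C/COC(C)=O | intermediate
6 | tert-butyl (2Z,6E)-8-acetoxy-2-(bromomethyl)-6-methylocta-2,6-dienoate | BrC/C(C(=O)OC(C)(C)C)=C\CC/C(C)=C/COC(C)=O | intermediate
7 | 2-methylbut-1-en-3-yne | C=C(C)C#C | starting material
8 | [(1E)-3-methylbuta-1,3-dien-1-yl]bis(2-methylpropyl)alumane | C=C(C)/C=C/[Al](CC(C)C)CC(C)C | intermediate (not isolated)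
9 | tert-butyl (3S,6E)-8-acetoxy-6-methyl-2-methylidene-3-[(1E)-3-methylbuta-1,3-dien-1-yl]oct-6-enoate | C=C(C(=O)OC(C)(C)C)[C@H](/C=C/C(C)=C)CC/C(C)=C/COC(C)=O | intermediate
10 | tert-butyl (3S,6E)-8-hydroxy-6-methyl-2-methylidene-3-[(1E)-3-methylbuta-1,3-dien-1-yl]oct-6-enoate | C=C(C(=O)OC(C)(C)C)[C@H](/C=C/C(C)=C)CC/C(C)=C/CO | intermediate
11 | tert-butyl (3S,6E)-6-methyl-2-methylidene-3-[(1E)-3-methylbuta-1,3-dien-1-yl]-8-oxooct-6-enoate | C=C(C(=O)OC(C)(C)C)[C@H](/C=C/C(C)=C)CC/C(C)=C/C=O | intermediate
12 | 3-methylbut-2-enal | CC(C)=CC=O | starting material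
13 | tert-butyl(dimethyl){[(1E)-3-methylbuta-1,3-dien-1-yl]oxy}silane | C=C(C)/C=C/O[Si](C)(C)C(C)(C)C | intermediate
14 | tert-butyl (3S,6E,8S,10E)-8-hydroxy-6,10-dimethyl-2-methylidene-3-[(1E)-3-methylbuta-1,3-dien-1-yl]-12-oxododeca-6,10-dienoate | C=C(C(=O)OC(C)(C)C)[C@H](/C=C/C(C)=C)CC/C(C)=C/[C@@H](O)C/C(C)=C/C=O | intermediate
15 | tert-butyl (3S,6E,8S,10E)-8-acetoxy-6,10-dimethyl-2-methylidene-3-[(1E)-3-methylbuta-1,3-dien-1-yl]-12-oxododeca-6,10-dienoate | C=C(C(=O)OC(C)(C)C)[C@H](/C=C/C(C)=C)CC/C(C)=C/[C@@H](OC(C)=O)C/C(C)=C/C=O | intermediate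
16 | (1R,2S,3E,7E,10S,11E)-10-acetoxy-6-(trimethylsilyloxy)cembra-3,7,11,15(17)-tetraen-16,2-olide (both C6 epimers) | C=C1C(=O)O[C@H]2/C=C(\C)CC(O[Si](C)(C)C)/C=C(\C)C[C@H](OC(C)=O)/C=C(\C)CC[C@H]12 | intermediate (not isolated)
17 | (1R,2S,3E,7E,10S,11E)-10-acetoxy-6-hydroxycembra-3,7,11,15(17)-tetraen-16,2-olide (both C6 epimers; trans-fused α-methylene-γ-lactone on the 14-membered ring) | C=C1C(=O)O[C@H]2/C=C(\C)CC(O)/C=C(\C)C[C@H](OC(C)=O)/C=C(\C)CC[C@H]12 | intermediate
18 | (1R,2S,3E,7E,10S,11E)-10-acetoxy-6-oxocembra-3,7,11,15(17)-tetraen-16,2-olide | C=C1C(=O)O[C@H]2/C=C(\C)CC(=O)/C=C(\C)C[C@H](OC(C)=O)/C=C(\C)CC[C@H]12 | intermediate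
19 | (1R,2S,3E,6S,7E,10S,11E)-10-acetoxy-6-hydroxycembra-3,7,11,15(17)-tetraen-16,2-olide | C=C1C(=O)O[C@H]2/C=C(\C)C[C@H](O)/C=C(\C)C[C@H](OC(C)=O)/C=C(\C)CC[C@H]12 | intermediate
20 | (1R,2S,3E,6S,7E,10S,11E)-6,10-diacetoxycembra-3,7,11,15(17)-tetraen-16,2-olide | C=C1C(=O)O[C@H]2/C=C(\C)C[C@H](OC(C)=O)/C=C(\C)C[C@H](OC(C)=O)/C=C(\C)CC[C@H]12 | target

**Step count and risks**

Total step count: 14. Longest linear sequence: 13 (steps 1–7 and 9–14; step 8 is a one-step branch).

Steps most likely to fail:

1. Step 11 (Proposed new method). What may go wrong: the allyl cation may exit by proton loss (ene-type) or by transannular attack of the C11=C12 alkene instead of lactonization, the s-cis diene may close a dihydropyran with the silylated aldehyde, the allylic acetate may ionize, or oligomerization may outrun cyclization.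

2. Step 5. What may go wrong: poor discrimination of the enantiotopic faces of the trisubstituted enoate by the copper catalyst, direct SN2 displacement of bromide, or transfer of an isobutyl or alkynyl group from aluminium. The fallback replaces allylic substitution by a Horner–Wadsworth–Emmons reaction, a rhodium-catalysed asymmetric conjugate addition and α-methylenation. It sets out from 3 and comes back at 10. tert-Butyl diethylphosphonoacetate, LiCl and DBU should give dienoate F1. Hydroboration of 7 with pinacolborane (Cp2Zr(H)Cl cat.) should give dienylboronate F2, which should add to F1 under [Rh(OH)(BINAP)]2 catalysis (Hayashi–Miyaura reaction, BINAP antipode chosen for 3R) to give conjugate adduct F3. K2CO3/MeOH should remove the acetate to give hydroxy ester F4. LDA (2.2 equiv) followed by dimethylmethylideneammonium iodide should give Mannich base F5, and MeI followed by NaHCO3 should eliminate trimethylamine from methiodide F6 to give 10.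

3. Step 13. What may go wrong: the macrocyclic conformation may override reagent control (poor facial selectivity), or conjugate reduction may compete. The fallback replaces the redox funnel by stereoinversion. It sets out from 17 and comes back at 20. The C6 epimers of 17 are separated by chromatography; the 6S epimer is 19 and goes on to step 14, and 6R alcohol F7 is esterified with inversion under Mitsunobu conditions (PPh3, DIAD, AcOH) to give 20 directly.

**Further compounds**

F1 | step 5 | dienoate, tert-butyl (2E,6E)-8-acetoxy-6-methylocta-2,6-dienoate | CC(C)(C)OC(=O)/C=C/CC/C(C)=C/COC(C)=O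
F2 | step 5 | dienylboronate, 4,4,5,5-tetramethyl-2-[(1E)-3-methylbuta-1,3-dien-1-yl]-1,3,2-dioxaborolane | C=C(C)/C=C/B1OC(C)(C)C(C)(C)O1
F3 | step 5 | conjugate adduct, tert-butyl (3R,6E)-8-acetoxy-6-methyl-3-[(1E)-3-methylbuta-1,3-dien-1-yl]oct-6-enoate | CC(C)(C)OC(=O)C[C@H](/C=C/C(C)=C)CC/C(C)=C/COC(C)=O
F4 | step 5 | hydroxy ester, tert-butyl (3R,6E)-8-hydroxy-6-methyl-3-[(1E)-3-methylbuta-1,3-dien-1-yl]oct-6-enoate | CC(C)(C)OC(=O)C[C@H](/C=C/C(C)=C)CC/C(C)=C/CO
F5 | step 5 | Mannich base, tert-butyl (3S,6E)-2-[(dimethylamino)methyl]-8-hydroxy-6-methyl-3-[(1E)-3-methylbuta-1,3-dien-1-yl]oct-6-enoate (C2 epimers) | CC(C)(C)OC(=O)C(CN(C)C)[C@H](/C=C/C(C)=C)CC/C(C)=C/CO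
F6 | step 5 | methiodide, {(3S,6E)-2-(tert-butoxycarbonyl)-8-hydroxy-6-methyl-3-[(1E)-3-methylbuta-1,3-dien-1-yl]oct-6-en-1-yl}trimethylammonium iodide (C2 epimers) | CC(C)(C)OC(=O)C(C[N+](C)(C)C)[C@H](/C=C/C(C)=C)CC/C(C)=C/CO.[I-]
F7 | step 13 | 6R alcohol, (1R,2S,3E,6R,7E,10S,11E)-10-acetoxy-6-hydroxycembra-3,7,11,15(17)-tetraen-16,2-olide | C=C1C(=O)O[C@H]2/C=C(\C)C[C@@H](O)/C=C(\C)C[C@H](OC(C)=O)/C=C(\C)CC[C@H]12
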